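## Retrosynthetic overview
1. The target has two aryl–CH2 bonds. Each is made by Cu-catalysed Kumada coupling of a benzyl-protected aryl Grignard with a primary alkyl iodide, one end at a time, from a mono-TBS-protected (2S,3R)-2,3-dimethylbutane-1,4-diol.
2. That differentiated diol comes from the cis-3,4-dimethyl-γ-butyrolactone, by saponification, O-methylation, TBS protection and LiAlH4 reduction.
3. The lactone comes from enzymatic (alcohol dehydrogenase) oxidative desymmetrisation of meso-2,3-dimethylbutane-1,4-diol. The meso diol comes from the cis-anhydride, which comes from syn-hydrogenation of 2,3-dimethylmaleic anhydride.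
4. No carbocycle is built, because both arenes enter pre-formed as benzyl-protected bromophenols. The only ring formed and opened is the lactone (formed in Step 3, opened in Step 4).

**Assumption:** horse-liver alcohol dehydrogenase (HLADH) gives the (3S,4R)-lactone **4**. If the (3R,4S) antipode formed instead, the two aryl Grignards would simply be used in the opposite order.

## Route

**Step 1**
Reactants: **1** 2,3-dimethylmaleic anhydride (3,4-dimethylfuran-2,5-dione)
Product: **2** cis-(meso)-3,4-dimethyloxolane-2,5-dione
Conditions: H2 (3 atm), 10% Pd/C, EtOAc, rt, 16 h; recrystallise to remove any trans isomer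
Reagents that add atoms: none (H2 adds only hydrogen)
Why: Heterogeneous hydrogenation is a syn addition to the tetrasubstituted C=C, so both new methyl-bearing carbons are cis and the product is meso. This step fixes relative configuration only.

**Step 2**
Reactants: **2**
Product: **3** (2R,3S)-2,3-dimethylbutane-1,4-diol (meso)
Conditions: LiAlH4, THF, 0 °C → rt, 4 h
Reagents that add atoms: none
Why: Hydride reduction of the anhydride C=O groups leaves both C–H stereocentres untouched, so the cis-anhydride gives the meso diol.

**Step 3**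
Reactants: **3**
Product: **4** (3S,4R)-3,4-dimethyloxolan-2-one (cis-lactone)
Conditions: horse-liver alcohol dehydrogenase (HLADH, EC 1.1.1.1), NAD+ (1 mol%), cyclohexanone (4 equiv), 0.1 M KPi pH 8.0, 30 °C, 48 h; then acidify to pH 3 and extract with Et2O
Reagents that add atoms: none (cyclohexanone only recycles NAD+ and leaves as cyclohexanol)
Why: The alcohol dehydrogenase oxidises one of the two enantiotopic CH2OH groups to the aldehyde, which closes to the lactol and is oxidised again to the lactone. This enantiotopic-group-selective oxidation (desymmetrisation) makes the chiral, differentiated cis-lactone and sets the absolute configuration of both methyl-bearing stereocentres.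

**Step 4**
Reactants: **4**, **5** iodomethane
Product: **6** methyl (2S,3R)-4-hydroxy-2,3-dimethylbutanoate
Conditions: (i) LiOH·H2O (1.0 equiv), THF/H2O 1:1, rt, 2 h; concentrate to dryness; (ii) MeI (3 equiv), DMF, rt, 12 h; use the crude directly in Step 5
Reagents that add atoms: MeI, CI; water (from LiOH·H2O), O
Why: Saponification opens the lactone to the carboxylate, and SN2 O-methylation of the carboxylate gives the hydroxy ester without acidification, so it cannot re-lactonise. This is a basic, non-enolising sequence, so the stereocentres are retained.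

**Step 5**
Reactants: **6**, **7** tert-butyldimethylsilyl chloride (TBSCl)
Product: **8** methyl (2S,3R)-4-[(tert-butyldimethylsilyl)oxy]-2,3-dimethylbutanoate
Conditions: TBSCl (1.2 equiv), imidazole (2.5 equiv), DMF, rt, 6 h
Reagents that add atoms: TBSCl, CC(C)(C)[Si](C)(C)Cl
Why: Corey silylation of the primary alcohol permanently marks one terminus, so the two ends of the chain stay distinguishable.

**Step 6**
Reactants: **8**
Product: **9** (2S,3R)-4-[(tert-butyldimethylsilyl)oxy]-2,3-dimethylbutan-1-ol
Conditions: LiAlH4, THF, 0 °C, 1 h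
Reagents that add atoms: none
Why: Ester-to-primary-alcohol reduction; the TBS ether is inert, and the stereocentres are untouched.

**Step 7**
Reactants: **9**, **10** iodine
Product: **11** tert-butyl[(2R,3S)-4-iodo-2,3-dimethylbutoxy]dimethylsilane
Conditions: I2 (1.3 equiv), PPh3 (1.3 equiv), imidazole (2.6 equiv), CH2Cl2, 0 °C → rt, 3 h
Reagents that add atoms: I2, [I][I]
Why: Garegg–Samuelsson (Appel-type) iodination is an SN2 at a primary, non-stereogenic carbon, so configuration is retained.

**Step 8**
Reactants: **12** 4-bromo-2,6-dimethoxyphenol, **13** benzyl bromide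
Product: **14** 2-(benzyloxy)-5-bromo-1,3-dimethoxybenzene
Conditions: BnBr (1.2 equiv), K2CO3 (2 equiv), DMF, 60 °C, 4 h
Reagents that add atoms: BnBr, BrCc1ccccc1
Why: Williamson O-benzylation masks the acidic phenol so the aryl Grignard can form, and the benzyl group can be removed by hydrogenolysis at the end.

**Step 9**
Reactants: **11**, **14**
Product: **15** tert-butyl{[(2R,3R)-4-[4-(benzyloxy)-3,5-dimethoxyphenyl]-2,3-dimethylbutyl]oxy}dimethylsilane
Conditions: 14 (2.5 equiv), Mg (2.6 equiv), THF, 60 °C, 2 h, to give ArMgBr; then 11, Li2CuCl4 (5 mol%), THF, 0 °C → rt, 12 h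
Reagents that add atoms: none (Mg is consumed as MgBrI)
Why: Cu-catalysed Kumada–Tamao–Corriu (Kochi-type) coupling forms the aryl–CH2 bond at a non-stereogenic primary carbon. The TBS ether, OMe and OBn groups are stable to ArMgBr, and the stereocentres are not involved.

**Step 10**
Reactants: **15**
Product: **16** (2R,3R)-4-[4-(benzyloxy)-3,5-dimethoxyphenyl]-2,3-dimethylbutan-1-ol
Conditions: TBAF (1.5 equiv), THF, 0 °C → rt, 3 h
Reagents that add atoms: none
Why: Fluoride-mediated desilylation frees the second terminus; the aryl benzyl ether is unaffected.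

**Step 11**
Reactants: **16**, **10** iodine
Product: **17** 2-(benzyloxy)-5-[(2R,3R)-4-iodo-2,3-dimethylbutyl]-1,3-dimethoxybenzene
Conditions: I2 (1.3 equiv), PPh3 (1.3 equiv), imidazole (2.6 equiv), CH2Cl2, 0 °C → rt, 3 h
Reagents that add atoms: I2, [I][I]
Why: Same primary-carbon Appel-type iodination as Step 7, with no stereochemical consequence.

**Step 12**
Reactants: **18** 4-bromo-2-methoxyphenol, **13** benzyl bromide
Product: **19** 1-(benzyloxy)-4-bromo-2-methoxybenzene
Conditions: BnBr (1.2 equiv), K2CO3 (2 equiv), DMF, 60 °C, 4 h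
Reagents that add atoms: BnBr, BrCc1ccccc1
Why: Williamson O-benzylation, as in Step 8.

**Step 13**
Reactants: **17**, **19**
Product: **20** 2-(benzyloxy)-5-{(2R,3S)-4-[4-(benzyloxy)-3-methoxyphenyl]-2,3-dimethylbutyl}-1,3-dimethoxybenzene
Conditions: 19 (2.5 equiv), Mg (2.6 equiv), THF, 60 °C, 2 h, to give ArMgBr; then 17, Li2CuCl4 (5 mol%), THF, 0 °C → rt, 12 h
Reagents that add atoms: none
Why: Second Cu-catalysed Kumada coupling at the other, non-stereogenic primary carbon completes the 1,4-diaryl-2,3-dimethylbutane skeleton with both stereocentres intact.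

**Step 14**
Reactants: **20**
Product: **21** 4-[(2R,3S)-4-(4-hydroxy-3-methoxyphenyl)-2,3-dimethylbutyl]-2,6-dimethoxyphenol (target)
Conditions: H2 (1 atm, or 3 atm if slow), 10% Pd(OH)2/C, EtOH/EtOAc 1:1, rt, 16 h
Reagents that add atoms: none
Why: Hydrogenolysis cleaves both O-benzyl ethers to the free phenols (toluene is lost), while the aryl methyl ethers and the non-benzylic stereocentres are untouched.

## Compound list
1 | 2,3-dimethylmaleic anhydride | CC1=C(C)C(=O)OC1=O | starting material
2 | (3R,4S)-3,4-dimethyloxolane-2,5-dione (cis, meso) | C[C@H]1C(=O)OC(=O)[C@H]1C | intermediate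
3 | (2R,3S)-2,3-dimethylbutane-1,4-diol (meso) | OC[C@H](C)[C@H](C)CO | intermediate
4 | (3S,4R)-3,4-dimethyloxolan-2-one | C[C@H]1COC(=O)[C@H]1C | intermediate
5 | iodomethane | CI | starting material (reagent)
6 | methyl (2S,3R)-4-hydroxy-2,3-dimethylbutanoate | OC[C@H](C)[C@H](C)C(=O)OC | intermediate
7 | TBSCl | CC(C)(C)[Si](C)(C)Cl | starting material (reagent)
8 | methyl (2S,3R)-4-(TBSO)-2,3-dimethylbutanoate | CC(C)(C)[Si](C)(C)OC[C@H](C)[C@H](C)C(=O)OC | intermediate
9 | (2S,3R)-4-(TBSO)-2,3-dimethylbutan-1-ol | CC(C)(C)[Si](C)(C)OC[C@H](C)[C@H](C)CO | intermediate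
10 | iodine | II | starting material (reagent)
11 | tert-butyl[(2R,3S)-4-iodo-2,3-dimethylbutoxy]dimethylsilane | CC(C)(C)[Si](C)(C)OC[C@H](C)[C@H](C)CI | intermediate
12 | 4-bromo-2,6-dimethoxyphenol | COc1cc(Br)cc(OC)c1O | starting material
13 | benzyl bromide | BrCc1ccccc1 | starting material (reagent)
14 | 2-(benzyloxy)-5-bromo-1,3-dimethoxybenzene | COc1cc(Br)cc(OC)c1OCc1ccccc1 | intermediate
15 | TBS ether of the syringyl-coupled alcohol, (2R,3R) | CC(C)(C)[Si](C)(C)OC[C@H](C)[C@H](C)Cc1cc(OC)c(OCc2ccccc2)c(OC)c1 | intermediate
16 | (2R,3R)-4-[4-(benzyloxy)-3,5-dimethoxyphenyl]-2,3-dimethylbutan-1-ol | OC[C@H](C)[C@H](C)Cc1cc(OC)c(OCc2ccccc2)c(OC)c1 | intermediate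
17 | 2-(benzyloxy)-5-[(2R,3R)-4-iodo-2,3-dimethylbutyl]-1,3-dimethoxybenzene | IC[C@H](C)[C@H](C)Cc1cc(OC)c(OCc2ccccc2)c(OC)c1 | intermediate
18 | 4-bromo-2-methoxyphenol | COc1cc(Br)ccc1O | starting material
19 | 1-(benzyloxy)-4-bromo-2-methoxybenzene | COc1cc(Br)ccc1OCc1ccccc1 | intermediate
20 | bis-O-benzyl target precursor, (2R,3S) | COc1cc(C[C@H](C)[C@H](C)Cc2cc(OC)c(OCc3ccccc3)c(OC)c2)ccc1OCc1ccccc1 | intermediate
21 | 4-[(2R,3S)-4-(4-hydroxy-3-methoxyphenyl)-2,3-dimethylbutyl]-2,6-dimethoxyphenol | COc1cc(C[C@H](C)[C@H](C)Cc2cc(OC)c(O)c(OC)c2)ccc1O | target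

## Totals
Total steps: 14. Longest linear sequence: 12 (Steps 1–7, 9, 10, 11, 13, 14). Steps 8 and 12 are short convergent branches from commercial phenols.

## Three steps most likely to fail
1. **Step 3 (HLADH desymmetrisation: enantiomeric excess, conversion, enzyme sense).**
   Fallback: organocatalytic methanolysis of the meso-anhydride **2** with a cinchona-alkaloid catalyst such as (DHQD)2AQN. Then reduce the acid of the hemiester selectively with BH3·SMe2 and close the lactone with cat. TsOH to give **4** (or its enantiomer, by switching to the pseudo-enantiomeric catalyst).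
2. **Steps 9 and 13 (Cu-catalysed Kumada couplings: biaryl homocoupling, reduction, incomplete conversion).**
   Fallback: oxidise the alcohol (DMP) to the aldehyde, add ArMgBr, then deoxygenate the benzylic alcohol (Et3SiH/TFA). This builds the aryl–CH2 bond by carbonyl addition and reduction instead of sp3–sp2 coupling.
3. **Step 4 (lactone opening without re-closure or α-epimerisation).**
   Fallback: open lactone **4** with Me(MeO)NH·HCl/AlMe3 to the hydroxy Weinreb amide and protect it as the TBS ether. Then reduce with LiAlH4 at −78 °C to the aldehyde and with NaBH4 to reach alcohol **9**.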